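The oxolane (O1, C2–C5) carries ring A (3-hydroxy-4,5-dimethoxyphenyl) at C2 and ring B (3,4,5-trimethoxyphenyl) at C5 on one face, and the C3 and C4 methyls, cis to each other, on the opposite face. Both methyl carbons are therefore disconnected together, back to the C3=C4 alkene of a cis-2,5-diaryl-2,5-dihydrofuran. A palladium-catalysed oxidative bis-methoxycarbonylation adds two ester carbons syn to that alkene, anti to the aryls, forming the C3–C and C4–C bonds and both stereocentres in one operation. The precursor, (2S,5R)-dihydrofuran 11 with the ring A phenol as its benzyl ether, comes from an iridium-catalysed allylic etherification followed by ring-closing metathesis; the esters are then reduced to methyls.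

Key step: step 8

Remark on numbering: O1, C2 (ring A), C3, C4, C5 (ring B); the target is (2S,3S,4R,5R), 11 is (2S,5R) and 12 is (2S,3S,4R,5R).

Assumption: with iridium/phosphoramidite catalysts the (Ra,R,R) ligand is taken to deliver oxygen nucleophiles to cinnamyl carbonates so that the aryl-bearing carbon becomes (R); should a first run show the opposite sense, the (Sa,S,S) ligand would be used with no other change.

Step 1
Reactants: 1 3-hydroxy-4,5-dimethoxybenzaldehyde
Product: 2 3-(benzyloxy)-4,5-dimethoxybenzaldehyde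
Conditions: BnBr (1.1 equiv), K2CO3 (1.5 equiv), DMF, 25 °C
Reagents that add atoms: benzyl bromide, BrCc1ccccc1
Why: Williamson ether synthesis on the only acidic OH; the benzyl ether is chosen because it should survive the Grignard reagent, alkoxide, ruthenium, palladium/CO and hydride steps and leaves last under neutral conditions that spare the acid-sensitive ring ether.

Step 2
Reactants: 2 3-(benzyloxy)-4,5-dimethoxybenzaldehyde; 3 vinylmagnesium bromide
Product: 4 rac-1-[3-(benzyloxy)-4,5-dimethoxyphenyl]prop-2-en-1-ol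
Conditions: 3 (1.3 equiv), THF, −78 → 0 °C; H2O then aq. NH4Cl
Reagents that add atoms: vinylmagnesium bromide (compound 3), C=C[Mg]Br
Why: Grignard 1,2-addition to the aryl aldehyde should give the racemic secondary allylic alcohol; the aryl ethers are inert and a neutral work-up avoids allylic transposition.

Step 3
Reactants: 4 rac-1-[3-(benzyloxy)-4,5-dimethoxyphenyl]prop-2-en-1-ol
Product: 5 (S)-1-[3-(benzyloxy)-4,5-dimethoxyphenyl]prop-2-en-1-ol
Conditions: immobilised Candida antarctica lipase B (Novozym 435), isopropenyl acetate (2 equiv), 4 Å molecular sieves, toluene, 30 °C, stopped just past half conversion; chromatography on Et3N-deactivated silica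
Reagents that add atoms: none
Why: Lipase-catalysed kinetic resolution by irreversible transesterification: this lipase acylates the (R)-enantiomer of 1-arylprop-2-en-1-ols (aryl as large group, vinyl as medium group), so the unreacted alcohol recovered should be the (S)-enantiomer, which is the C2 configuration of the target.

Step 4
Reactants: 6 methyl (E)-3-(3,4,5-trimethoxyphenyl)prop-2-enoate
Product: 7 (E)-3-(3,4,5-trimethoxyphenyl)prop-2-en-1-ol
Conditions: i-Bu2AlH (2.5 equiv), CH2Cl2, −78 → 0 °C; aq. potassium sodium tartrate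
Reagents that add atoms: none
Why: Aluminium hydride 1,2-reduction of a conjugated ester should give the allylic alcohol without touching the alkene, and the E geometry is retained.

Step 5
Reactants: 7 (E)-3-(3,4,5-trimethoxyphenyl)prop-2-en-1-ol
Product: 8 tert-butyl (E)-3-(3,4,5-trimethoxyphenyl)prop-2-en-1-yl carbonate
Conditions: Boc2O (1.3 equiv), Bu4NHSO4 (5 mol%), 30% aq. NaOH, CH2Cl2, 0 → 25 °C
Reagents that add atoms: di-tert-butyl dicarbonate, CC(C)(C)OC(=O)OC(=O)OC(C)(C)C
Why: Phase-transfer O-acylation of a primary allylic alcohol; the tert-butyl carbonate is chosen because the tert-butoxide it releases in step 6 is too hindered to compete with the desired alkoxide.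

Step 6
Reactants: 5 (S)-1-[3-(benzyloxy)-4,5-dimethoxyphenyl]prop-2-en-1-ol; 8 tert-butyl (E)-3-(3,4,5-trimethoxyphenyl)prop-2-en-1-yl carbonate
Product: 10 (S)-1-[3-(benzyloxy)-4,5-dimethoxyphenyl]prop-2-en-1-yl (R)-1-(3,4,5-trimethoxyphenyl)prop-2-en-1-yl ether, via copper alkoxide of the ring A alcohol 9 (not isolated)
Conditions: 5 (1.2 equiv), n-BuLi (1.2 equiv), THF, 0 °C, then CuI (1.2 equiv), 25 °C; then 8 (1.0 equiv), [Ir(cod)Cl]2 (2 mol%), (Ra,R,R)-O,O′-(1,1′-binaphthalene-2,2′-diyl) N,N-bis(1-phenylethyl)phosphoramidite (4 mol%, catalyst preactivated with n-PrNH2), THF, 25 °C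
Reagents that add atoms: CuI, [Cu]I (supplies the copper of intermediate 9 only; none of it remains in 10)
Why: Iridium-catalysed asymmetric allylic etherification with a monovalent copper alkoxide: the cyclometalated iridium phosphoramidite ionises the linear carbonate and the alkoxide attacks the aryl-bearing allyl terminus (branched product), the ligand setting the new ring B carbon as (R) under catalyst control while the (S) carbon of the alkoxide is not involved.

Step 7
Reactants: 10 (S)-1-[3-(benzyloxy)-4,5-dimethoxyphenyl]prop-2-en-1-yl (R)-1-(3,4,5-trimethoxyphenyl)prop-2-en-1-yl ether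
Product: 11 (2S,5R)-2-[3-(benzyloxy)-4,5-dimethoxyphenyl]-5-(3,4,5-trimethoxyphenyl)-2,5-dihydrofuran (aryls cis)
Conditions: second-generation Grubbs catalyst (3 mol%), CH2Cl2 (0.02 M), 40 °C, argon; product kept under argon and used promptly
Reagents that add atoms: none
Why: Ring-closing metathesis of the two terminal vinyl groups should close the five-membered ring with loss of ethene; neither stereocentre is touched, so the (S,R) ether gives the cis-2,5-diaryl ring.

Step 8
Reactants: 11 (2S,5R)-2-[3-(benzyloxy)-4,5-dimethoxyphenyl]-5-(3,4,5-trimethoxyphenyl)-2,5-dihydrofuran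
Product: 12 dimethyl (2S,3S,4R,5R)-2-[3-(benzyloxy)-4,5-dimethoxyphenyl]-5-(3,4,5-trimethoxyphenyl)oxolane-3,4-dicarboxylate (esters cis to each other, trans to both aryls)
Conditions: Pd(OCOCF3)2 (5 mol%), N,N′-bis(2,6-dimethylphenyl)butane-2,3-diimine (5.5 mol%), p-TsOH·H2O (5 mol%), p-benzoquinone (1.5 equiv), CO (4 bar), MeOH/THF 7:1, 20 °C
Reagents that add atoms: carbon monoxide, [C-]#[O+]; methanol, CO
Why: A cationic diimine-ligated divalent palladium methoxycarbonyl complex, formed from Pd(OCOCF3)2, CO and methanol, coordinates the C3=C4 alkene and inserts it syn, giving a C3–CO2Me bond and a C4–Pd bond held in a five-membered chelate by the new ester carbonyl; CO then inserts into the C4–Pd bond with retention and methanolysis of the acyl releases 12 and zerovalent palladium, which p-benzoquinone returns to the divalent state. The closest known reaction type is the palladium-catalysed oxidative bis-alkoxycarbonylation of 1,2-disubstituted and cyclic alkenes to succinic diesters, an established stereospecific syn addition. No ring is closed. C3 and C4 are the new stereocentres: their cis relationship follows from the syn insertion mechanism, and their configuration relative to C2 and C5 is set by the substrate, because the metal can reach only the face of the flat dihydrofuran that carries the two hydrogens, ring A and ring B both covering the other. The selectivity still needed is carbonylation over β-hydride elimination toward the syn hydrogen at C5, which would lead to a 2,5-diarylfuran; 4 bar of CO, the chelated alkyl intermediate and 20 °C are chosen to keep CO insertion ahead, and the aryl ethers are inert.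

Step 9
Reactants: 12 dimethyl (2S,3S,4R,5R)-2-[3-(benzyloxy)-4,5-dimethoxyphenyl]-5-(3,4,5-trimethoxyphenyl)oxolane-3,4-dicarboxylate
Product: 13 [(2S,3R,4S,5R)-2-[3-(benzyloxy)-4,5-dimethoxyphenyl]-5-(3,4,5-trimethoxyphenyl)oxolane-3,4-diyl]dimethanol
Conditions: LiAlH4 (3 equiv), THF, 0 °C; H2O, 15% aq. NaOH, H2O
Reagents that add atoms: none
Why: Hydride reduction of both esters to primary alcohols should be fast enough at 0 °C that the cis diester is not epimerised; the ring ether and the benzyl ether are inert.

Step 10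
Reactants: 13 [(2S,3R,4S,5R)-2-[3-(benzyloxy)-4,5-dimethoxyphenyl]-5-(3,4,5-trimethoxyphenyl)oxolane-3,4-diyl]dimethanol
Product: 14 [(2S,3R,4S,5R)-2-[3-(benzyloxy)-4,5-dimethoxyphenyl]-5-(3,4,5-trimethoxyphenyl)oxolane-3,4-diyl]bis(methylene) dimethanesulfonate
Conditions: MsCl (3 equiv), Et3N (4 equiv), CH2Cl2, −10 °C, short reaction time; used crude
Reagents that add atoms: methanesulfonyl chloride, CS(=O)(=O)Cl
Why: Sulfonylation of both primary alcohols through the sulfene pathway with excess reagent at low temperature should be faster than ring closure of the monomesylate onto its neighbour.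

Step 11
Reactants: 14 [(2S,3R,4S,5R)-2-[3-(benzyloxy)-4,5-dimethoxyphenyl]-5-(3,4,5-trimethoxyphenyl)oxolane-3,4-diyl]bis(methylene) dimethanesulfonate
Product: 15 (2S,3S,4R,5R)-2-[3-(benzyloxy)-4,5-dimethoxyphenyl]-3,4-dimethyl-5-(3,4,5-trimethoxyphenyl)oxolane
Conditions: LiBHEt3 (6 equiv), THF, 0 → 25 °C; aq. NH4Cl
Reagents that add atoms: none
Why: SN2 displacement of the two primary mesylates by the strongly nucleophilic borohydride should turn both CH2OMs groups into methyls, the standard sulfonate-reduction endgame for 3,4-bis(hydroxymethyl)oxolane lignans; no stereocentre is involved.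

Step 12
Reactants: 15 (2S,3S,4R,5R)-2-[3-(benzyloxy)-4,5-dimethoxyphenyl]-3,4-dimethyl-5-(3,4,5-trimethoxyphenyl)oxolane
Product: 16 5-[(2S,3S,4R,5R)-3,4-dimethyl-5-(3,4,5-trimethoxyphenyl)oxolan-2-yl]-2,3-dimethoxyphenol (target)
Conditions: H2 (1 atm), 10% Pd/C, EtOAc, 25 °C, stopped at full consumption of 15
Reagents that add atoms: none
Why: Catalytic hydrogenolysis of the aryl benzyl ether is expected to be much faster than cleavage of the hindered secondary ring C–O bonds, so the phenol should be freed under neutral conditions without epimerising C2 or C5.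

Compound list
1 | 3-hydroxy-4,5-dimethoxybenzaldehyde | COc1cc(C=O)cc(O)c1OC | starting material
2 | 3-(benzyloxy)-4,5-dimethoxybenzaldehyde | COc1cc(C=O)cc(OCc2ccccc2)c1OC | intermediate
3 | vinylmagnesium bromide | C=C[Mg]Br | starting material
4 | rac-1-[3-(benzyloxy)-4,5-dimethoxyphenyl]prop-2-en-1-ol | COc1cc(C(O)C=C)cc(OCc2ccccc2)c1OC | intermediate
5 | (S)-1-[3-(benzyloxy)-4,5-dimethoxyphenyl]prop-2-en-1-ol | COc1cc([C@@H](O)C=C)cc(OCc2ccccc2)c1OC | intermediate
6 | methyl (E)-3-(3,4,5-trimethoxyphenyl)prop-2-enoate | COC(=O)/C=C/c1cc(OC)c(OC)c(OC)c1 | starting material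
7 | (E)-3-(3,4,5-trimethoxyphenyl)prop-2-en-1-ol | OC/C=C/c1cc(OC)c(OC)c(OC)c1 | intermediate
8 | tert-butyl (E)-3-(3,4,5-trimethoxyphenyl)prop-2-en-1-yl carbonate | CC(C)(C)OC(=O)OC/C=C/c1cc(OC)c(OC)c(OC)c1 | intermediate
9 | monovalent copper alkoxide of (S)-alcohol 5 (formed in the flask) | COc1cc([C@@H](O[Cu])C=C)cc(OCc2ccccc2)c1OC | intermediate
10 | (S)-1-[3-(benzyloxy)-4,5-dimethoxyphenyl]prop-2-en-1-yl (R)-1-(3,4,5-trimethoxyphenyl)prop-2-en-1-yl ether | COc1cc([C@@H](O[C@H](C=C)c2cc(OC)c(OC)c(OC)c2)C=C)cc(OCc3ccccc3)c1OC | intermediate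
11 | (2S,5R)-2-[3-(benzyloxy)-4,5-dimethoxyphenyl]-5-(3,4,5-trimethoxyphenyl)-2,5-dihydrofuran | COc1cc([C@H]2O[C@@H](c3cc(OC)c(OC)c(OC)c3)C=C2)cc(OCc4ccccc4)c1OC | intermediate
12 | dimethyl (2S,3S,4R,5R)-2-[3-(benzyloxy)-4,5-dimethoxyphenyl]-5-(3,4,5-trimethoxyphenyl)oxolane-3,4-dicarboxylate | COc1cc([C@H]2O[C@@H](c3cc(OC)c(OC)c(OC)c3)[C@H](C(=O)OC)[C@@H]2C(=O)OC)cc(OCc4ccccc4)c1OC | intermediate
13 | [(2S,3R,4S,5R)-2-[3-(benzyloxy)-4,5-dimethoxyphenyl]-5-(3,4,5-trimethoxyphenyl)oxolane-3,4-diyl]dimethanol | COc1cc([C@H]2O[C@@H](c3cc(OC)c(OC)c(OC)c3)[C@H](CO)[C@@H]2CO)cc(OCc4ccccc4)c1OC | intermediate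
14 | [(2S,3R,4S,5R)-2-[3-(benzyloxy)-4,5-dimethoxyphenyl]-5-(3,4,5-trimethoxyphenyl)oxolane-3,4-diyl]bis(methylene) dimethanesulfonate | COc1cc([C@H]2O[C@@H](c3cc(OC)c(OC)c(OC)c3)[C@H](COS(C)(=O)=O)[C@@H]2COS(C)(=O)=O)cc(OCc4ccccc4)c1OC | intermediate
15 | (2S,3S,4R,5R)-2-[3-(benzyloxy)-4,5-dimethoxyphenyl]-3,4-dimethyl-5-(3,4,5-trimethoxyphenyl)oxolane | COc1cc([C@H]2O[C@@H](c3cc(OC)c(OC)c(OC)c3)[C@H](C)[C@@H]2C)cc(OCc4ccccc4)c1OC | intermediate
16 | 5-[(2S,3S,4R,5R)-3,4-dimethyl-5-(3,4,5-trimethoxyphenyl)oxolan-2-yl]-2,3-dimethoxyphenol | COc1cc([C@H]2O[C@@H](c3cc(OC)c(OC)c(OC)c3)[C@H](C)[C@@H]2C)cc(O)c1OC | target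

Total step count: 12.
Longest linear sequence: 10 steps (steps 1, 2, 3, 6, 7, 8, 9, 10, 11, 12, from compound 1); steps 4 and 5 form the short ring B branch.

Steps most likely to fail

Step 8. The double carbonylation may be outrun by β-hydride elimination and oxidative aromatisation of the dihydrofuran, or by acid-promoted ionisation of the allylic, benzylic C2–O and C5–O bonds in methanol; insertion of the hindered ring alkene may also be slow. The fallback sets out from 11 and installs the two carbons by boron chemistry. Syn diboration with B2pin2 and Pt(dba)2 in toluene at 50 °C, again from the face opposite the aryls, should give (2S,3S,4R,5R)-3,4-bis(pinacolatoboryl)-2-[3-(benzyloxy)-4,5-dimethoxyphenyl]-5-(3,4,5-trimethoxyphenyl)oxolane F1. A double Matteson homologation with chloromethyllithium (BrCH2Cl, n-BuLi, THF, −78 → 25 °C), which proceeds with retention at the migrating carbons, should give the 3,4-bis(pinacolatoborylmethyl)oxolane F2. Oxidation with NaOH/H2O2 then gives the diol, and the fallback comes back to the route at 13.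

Step 6. Attack of the hindered secondary alkoxide may be slow, branched regioselectivity may erode, or a mismatched pairing of catalyst and chiral alkoxide may lower the diastereoselectivity. The fallback sets out from 8 and 9 and separates the creation of the ring B stereocentre from the C–O coupling. The same iridium/phosphoramidite catalyst with Et3SiOK as a small hydroxide surrogate should give (R)-triethyl{[1-(3,4,5-trimethoxyphenyl)prop-2-en-1-yl]oxy}silane F3. Bu4NF frees (R)-1-(3,4,5-trimethoxyphenyl)prop-2-en-1-ol F4, and Boc2O gives the branched tert-butyl (R)-1-(3,4,5-trimethoxyphenyl)prop-2-en-1-yl carbonate F5. A stereospecific rhodium-catalysed allylic etherification (RhCl(PPh3)3, P(OMe)3, THF, 0 → 25 °C) of F5 with copper alkoxide 9 proceeds with net retention at the ring B carbon, and the fallback comes back to the route at 10.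

Step 11. Hydride may attack sulfur instead of carbon and free an alkoxide that closes onto the neighbouring mesylate, giving a bicyclic ether in place of the two methyls. The fallback sets out from 14 and replaces the hydride displacement by halide exchange and radical reduction. A Finkelstein reaction (NaI, butanone, reflux) should give (2S,3S,4R,5R)-2-[3-(benzyloxy)-4,5-dimethoxyphenyl]-3,4-bis(iodomethyl)-5-(3,4,5-trimethoxyphenyl)oxolane F6. Radical dehalogenation with Bu3SnH and AIBN in toluene at 80 °C should then give both methyls, and the fallback comes back to the route at 15.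

Further compounds
F1 | step 8 | (2S,3S,4R,5R)-3,4-bis(pinacolatoboryl)-2-[3-(benzyloxy)-4,5-dimethoxyphenyl]-5-(3,4,5-trimethoxyphenyl)oxolane | COc1cc([C@H]2O[C@@H](c3cc(OC)c(OC)c(OC)c3)[C@H](B4OC(C)(C)C(C)(C)O4)[C@@H]2B5OC(C)(C)C(C)(C)O5)cc(OCc6ccccc6)c1OC
F2 | step 8 | (2S,3S,4R,5R)-3,4-bis(pinacolatoborylmethyl)-2-[3-(benzyloxy)-4,5-dimethoxyphenyl]-5-(3,4,5-trimethoxyphenyl)oxolane | COc1cc([C@H]2O[C@@H](c3cc(OC)c(OC)c(OC)c3)[C@H](CB4OC(C)(C)C(C)(C)O4)[C@@H]2CB5OC(C)(C)C(C)(C)O5)cc(OCc6ccccc6)c1OC
F3 | step 6 | (R)-triethyl{[1-(3,4,5-trimethoxyphenyl)prop-2-en-1-yl]oxy}silane | CC[Si](CC)(CC)O[C@H](C=C)c1cc(OC)c(OC)c(OC)c1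
F4 | step 6 | (R)-1-(3,4,5-trimethoxyphenyl)prop-2-en-1-ol | O[C@H](C=C)c1cc(OC)c(OC)c(OC)c1
F5 | step 6 | tert-butyl (R)-1-(3,4,5-trimethoxyphenyl)prop-2-en-1-yl carbonate | CC(C)(C)OC(=O)O[C@H](C=C)c1cc(OC)c(OC)c(OC)c1
F6 | step 11 | (2S,3S,4R,5R)-2-[3-(benzyloxy)-4,5-dimethoxyphenyl]-3,4-bis(iodomethyl)-5-(3,4,5-trimethoxyphenyl)oxolane | COc1cc([C@H]2O[C@@H](c3cc(OC)c(OC)c(OC)c3)[C@H](CI)[C@@H]2CI)cc(OCc4ccccc4)c1OC
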